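The north and south-west runs show X appearing behind Z, and reaching more in south-west (3.8%) than in north (1.3%) at the same last time, so we carry one number from them to blue.

| setting | north | south-west | blue | green | amber |
|---|---|---|---|---|---|
| G | 5 mM | 5 mM | 5.0 mM | 5.0 mM | 5.0 mM |
| E | 14 mM | 23 mM | 20.0 mM | 12.5 mM | 10.0 mM |
| J | 25 mM | 25 mM | 25.0 mM | 25.0 mM | 25.0 mM |
| remark | run made earlier | run made earlier |  |  |  |
| time |  |  | 3.0 min | 3.0 min | 3.0 min |

| run | time / s | X / % | Z / % |
|---|---|---|---|
| north | 25.0 | 0 | 24.6 |
| north | 50.0 | 0.4 | 31.0 |
| north | 60.0 | 0.8 | 32.9 |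
| north | 90.0 | 1.3 | 36.6 |
| south-west | 12.0 | 0.2 | 24.7 |
| south-west | 30.0 | 0.9 | 37.4 |
| south-west | 60.0 | 1.7 | 44.8 |
| south-west | 90.0 | 3.8 | 48.7 |

(standard deviation of a reading: 0.3 percentage points)

- which of these holds the largest part of the G at the end of blue (G / X / Z)
- which of these holds the largest part of the G at the end of green (G / X / Z)
- which of these holds the largest part of the G at the end of amber (G / X / Z)
- X at the end of blue, in percent of the G charged



Take dX/dt = kX·cE·Z, with X and Z as shares of the G charged. Integrated, this is X = kX × mean cE × exposure, where the exposure is the time integral of the Z share. Trapezoids through the readings give 23.6 s for north and 33.4 s for south-west. Mean cE is the charge less cG times the mean Z share. Pooling the last X readings gives the X constant kX = 0.0507 M⁻¹ s⁻¹, a reading that carries their scatter.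

For blue we take the south-west exposure and then hold its last Z to the end. That gives 77.3 s, a mean cE of 17.9 mM, and X of 6.99%.

The forecast, reasoning that “Z rises fast, then creeps on, more slowly than simple mass action predicts, so neither run has reached equilibrium.”, names Z, G and G for blue, green and amber, and X of 6.5% in blue, which is lower than ours.

The flasks give Z, G and G, and blue ends with X at 5.66%.

    G + E ⇌ J + Z (K = 0.880, k = 1.34 M⁻¹ s⁻¹)
    Z + E ⇌ J + X (K = 0.228, k = 0.0534 M⁻¹ s⁻¹)
    J → L (k = 0.00652 s⁻¹)

X stays low in blue mainly because the time given is short: left ten times as long, it reaches 62.1%. Part of the lead of Z in blue comes from J going on to L: with that step struck out, the leader in blue changes. The simulated Z values now put the blue exposure at 70.7 s, so kX with the half-time cE gives 6.26%. A neighbour of blue charged with 50 mM of E, given the same exposure per unit of final Z and its end cE, comes to 18.5%, and that flask holds 19.9%.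

The numbers in the tables are simulated on assumed constants, noise included.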